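I began from slowness: none of the solid first nucleophile is in solution at the start, and in the east run the target trails the other capture product for days, so I expected their ratio to rise from zero.

the same everywhere: second nucleophile 0.0285 M

| run | substrate | solid first nucleophile | remark | time |
|---|---|---|---|---|
| east | 0.030 M | 0.030 M | run made earlier |  |
| west | 0.030 M | 0.12 M | run made earlier |  |
| north | 0.060 M | 0.060 M | run made earlier |  |
| flask | 0.030 M | 0.0600 M |  | 15 d |

| run | time / d | target / % | other capture product / % |
|---|---|---|---|
| east | 1.25 | 2 | 8 |
| east | 2.50 | 4 | 13 |
| east | 5.00 | 6 | 19 |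
| east | 10.0 | 9 | 20 |
| east | 20.0 | 10 | 20 |
| west | 4.00 | 6 | 16 |
| west | 8.00 | 8 | 18 |
| west | 10.0 | 7 | 21 |
| west | 15.0 | 9 | 21 |
| west | 20.0 | 9 | 19 |
| north | 4.00 | 7 | 14 |
| north | 8.00 | 9 | 16 |
| north | 10.0 | 11 | 19 |
| north | 15.0 | 7 | 22 |
| north | 20.0 | 9 | 17 |

(readings scatter by 1.5 percentage points)

- what was read earlier has a scatter of 1.5 percentage points, one standard deviation
- at the start none of the solid first nucleophile is in solution

- ratio of target to other capture product at 4.0 h
- ratio of target to other capture product at 15 d

I carried one quantity: the ratio at the first east reading divided by the time since the start, 0.200 d⁻¹, the opening climb. I assumed that it passes from the east run to this flask, which has the same second nucleophile charge. Expecting the curve to bow over, I took the straight line from zero as a floor at 4.0 h, 0.0333. The first east reading of the ratio itself, 0.250, was my ceiling, and I found no way to tighten it, since a line through a reading shifted by its scatter gives another floor and not a ceiling. For 15 d, this flask's solid charge lies between the east and west charges, so I bracketed the ratio by the west reading at 15.0 d, 0.429, and the east reading at 20.0 d, 0.500.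

The forecast, holding that “the target lags”, gave 0.2 and 0.45, the first above my floor and below my ceiling, and the second inside my late bracket.

The flask gave 0.0415 at 4.0 h and 0.460 at 15 d.

    substrate → intermediate (k = 0.0120 h⁻¹)
    first nucleophile + intermediate → target (k = 36.0 L mol⁻¹ h⁻¹)
    second nucleophile + intermediate → other capture product (k = 17.0 L mol⁻¹ h⁻¹)
    intermediate → solvolysis product (k = 1.10 h⁻¹)
    solid first nucleophile ⇌ first nucleophile, rate k5*(cs5 - [first nucleophile]) while solid is left; crystals form when [first nucleophile] > cs5 (solubility = 25.0 mM, k = 0.0110 h⁻¹)
    intermediate → side product (k = 0.0520 h⁻¹)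
    target ⇌ isomer of the product (K = 0.870, k = 0.0660 h⁻¹)

At 1.50 d the solid first nucleophile in this flask still stood at 86.2% of its charge. The flask's own climb to 4.0 h was 0.249 d⁻¹, steeper than the 0.200 d⁻¹ read in the east run. Scaling my floor by the second nucleophile charges gives 0.00864 for the neighbour charged with 0.11 M, and that neighbour stood at 0.0103.

The readings are simulated from invented constants, and the scatter is random.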